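**Retrosynthetic overview**

1. Target 14 is the all-cis tetrahydrofuran (ring O1, C2–C5; C9 = hydroxymethyl carbon on C3, C7′ = benzylic carbon on C4). It comes from all-cis acid 13 (C9 carboxyl to CH2OH), and 13 from (S)-2,5-dihydrofuran-3-carboxylic acid 12 by syn hydrogenation of C3=C4 on the face opposite the C2 aryl group.
2. Acid 12 comes from racemic acid 10 by salt resolution; 10 from ester 9; 9 from the 4-arylidene tetrahydrofuran-3,3-diester 8 by loss of one ester and shift of the C4=C7′ alkene into the ring.
3. The strategy rests on three features of the ring: O1–C2 lies β to C3, the ring bond C3–C4 ends on a carbon that can come from an alkyne, and C7′ carries the dimethoxyphenyl ring.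
4. Diester 8 is therefore assembled in one pot from benzylidene malonate 3 (C2 with its aryl, C3, C9), propargyl alcohol 4 (O1, C5, C4, C7′) and aryl iodide 5, forming O1–C2, C3–C4 and C7′–aryl.
5. The tetrahydrofuran is the only ring made (step 2); both arenes are bought, and 3 comes from aldehyde 1 and malonate 2 by Knoevenagel condensation.

Key step: step 2

Assumption: the route is written for the enantiomer of 1-phenylethylamine whose salt with the (S)-acid is the less soluble of the two diastereomeric salts.

**Route**

Step 1
Reactants: 1 3,4,5-trimethoxybenzaldehyde; 2 diethyl malonate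
Product: 3 diethyl 2-(3,4,5-trimethoxybenzylidene)malonate
Conditions: piperidine (0.1 equiv), AcOH (0.1 equiv), toluene, reflux, azeotropic removal of water
Reagents that add atoms: none
Why: Knoevenagel condensation of a non-enolisable aryl aldehyde with a malonate, driven to completion by removal of water; no stereocentre is formed.

Step 2
Reactants: 3 diethyl 2-(3,4,5-trimethoxybenzylidene)malonate; 4 propargyl alcohol; 5 4-iodo-1,2-dimethoxybenzene
Product: 8 diethyl (Z)-4-(3,4-dimethoxybenzylidene)-2-(3,4,5-trimethoxyphenyl)dihydrofuran-3,3(2H)-dicarboxylate (racemic at C2), via lithium prop-2-yn-1-olate 6 (not isolated), via oxa-Michael adduct lithium enolate 7 (not isolated)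
Conditions: 4 (1.6 equiv), n-BuLi (1.5 equiv), THF, 0 °C; then 3 (1.0 equiv), rt; then 5 (1.5 equiv), PdCl2(PPh3)2 (5 mol %) prereduced with n-BuLi (10 mol %), THF–DMSO, rt
Reagents that add atoms: none
Why: Oxa-Michael addition of alkoxide 6 to the β-carbon of 3 forms O1–C2 reversibly and gives malonate enolate 7, while oxidative addition of 5 to zerovalent palladium (made from PdCl2(PPh3)2 and n-BuLi) gives an arylpalladium iodide that binds the alkyne of 7. The malonate carbon C3 attacks the internal alkyne carbon on the side away from palladium, closing the tetrahydrofuran ring (C3–C4) in the 5-exo-dig mode, and reductive elimination from the vinyl(aryl)palladium then forms the C7′–aryl bond with the aryl group trans to C3, which is the Z alkene. The closest known reaction type is this same palladium-mediated three-component coupling of propargyl alkoxides, alkylidene malonates and aryl halides to 4-arylidene tetrahydrofurans, a conjugate addition, anti carbopalladation and cross-coupling cascade. C2 is the only new stereocentre and, since it arises in the reversible oxa-Michael step with no chiral element present, it is formed as the racemate that step 5 resolves. The step needs ring closure to outrun retro-Michael loss of the alkoxide and aryl–alkynyl coupling at the terminal C–H, and exo rather than endo attack; the irreversible carbopalladation drains the Michael equilibrium, the stabilised carbanion sits three atoms from the alkyne so the intramolecular attack is fast without a copper co-catalyst, and that tether length makes the six-membered endo closure geometrically poor.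

Step 3
Reactants: 8 diethyl (Z)-4-(3,4-dimethoxybenzylidene)-2-(3,4,5-trimethoxyphenyl)dihydrofuran-3,3(2H)-dicarboxylate
Product: 9 ethyl 4-(3,4-dimethoxybenzyl)-2-(3,4,5-trimethoxyphenyl)-2,5-dihydrofuran-3-carboxylate (racemic)
Conditions: LiCl (3 equiv), H2O (2 equiv), DMSO, 150 °C, Ar; then DBU (0.2 equiv), 60 °C
Reagents that add atoms: none
Why: Krapcho dealkoxycarbonylation, in which chloride dealkylates one ethyl ester and CO2 is lost to leave a dienolate (C3–C4=C7′) that is protonated at C7′ or, after DBU equilibration of the α-protonated isomer, settles as the ester-conjugated tetrasubstituted C3=C4 alkene, which is endocyclic in a five-membered ring; no stereocentre is set and C2 stays racemic.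

Step 4
Reactants: 9 ethyl 4-(3,4-dimethoxybenzyl)-2-(3,4,5-trimethoxyphenyl)-2,5-dihydrofuran-3-carboxylate
Product: 10 4-(3,4-dimethoxybenzyl)-2-(3,4,5-trimethoxyphenyl)-2,5-dihydrofuran-3-carboxylic acid (racemic)
Conditions: LiOH·H2O (3 equiv), THF–MeOH–H2O, 40 °C, Ar; then 1 M HCl, 0 °C
Reagents that add atoms: lithium hydroxide, [Li+].[OH-]
Why: Ester saponification by acyl substitution under mild conditions; C2–H is not vinylogous to the carbonyl group and is therefore not acidified, so the alkene position should hold.

Step 5
Reactants: 10 4-(3,4-dimethoxybenzyl)-2-(3,4,5-trimethoxyphenyl)-2,5-dihydrofuran-3-carboxylic acid (racemic)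
Product: 11 1-phenylethylammonium (S)-4-(3,4-dimethoxybenzyl)-2-(3,4,5-trimethoxyphenyl)-2,5-dihydrofuran-3-carboxylate
Conditions: 1-phenylethylamine (0.5 equiv; whichever enantiomer crystallises with the (S)-acid), EtOH, 70 °C to rt; recrystallise from EtOH to constant rotation
Reagents that add atoms: 1-phenylethylamine, CC(N)c1ccccc1
Why: Classical resolution by crystallisation of a diastereomeric ammonium carboxylate salt with half an equivalent of amine, so that the less soluble salt separates and the other enantiomer stays in solution as the free acid; the C2 configuration of the crystals is to be confirmed by X-ray diffraction against the known amine centre.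

Step 6
Reactants: 11 1-phenylethylammonium (S)-4-(3,4-dimethoxybenzyl)-2-(3,4,5-trimethoxyphenyl)-2,5-dihydrofuran-3-carboxylate
Product: 13 (2R,3S,4R)-4-(3,4-dimethoxybenzyl)-2-(3,4,5-trimethoxyphenyl)tetrahydrofuran-3-carboxylic acid (all-cis), via free (S)-dihydrofuran acid 12 (not isolated)
Conditions: 1 M HCl/EtOAc partition, 0 °C; then H2 (4 bar), PtO2 (5 mol %), EtOAc, rt
Reagents that add atoms: none
Why: Acidification frees acid 12, and heterogeneous syn hydrogenation of the tetrasubstituted alkene occurs on the face of the nearly planar dihydrofuran opposite the C2 aryl group, so both new hydrogens enter cis to C2–H and the carboxyl group (C3, S) and the benzyl group (C4, R) end up cis to the aryl group; platinum in a neutral solvent is chosen because it is less prone than palladium to alkene migration and to hydrogenolysis of the benzylic C2–O bond.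

Step 7
Reactants: 13 (2R,3S,4R)-4-(3,4-dimethoxybenzyl)-2-(3,4,5-trimethoxyphenyl)tetrahydrofuran-3-carboxylic acid
Product: 14 [(2R,3R,4R)-4-(3,4-dimethoxybenzyl)-2-(3,4,5-trimethoxyphenyl)tetrahydrofuran-3-yl]methanol (target; all three substituents cis)
Conditions: LiAlH4 (3 equiv), THF, 0 °C to reflux; then H2O, 15% aq NaOH, H2O
Reagents that add atoms: none
Why: LiAlH4 reduction of a carboxylic acid to the primary alcohol by way of the lithium carboxylate, whose α-carbon is not enolised, so the less stable 2,3-cis arrangement should be kept (the C3 descriptor changes from S to R only through the change in substituent priority).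

**Compound list**

1 | 3,4,5-trimethoxybenzaldehyde | COc1cc(C=O)cc(OC)c1OC | starting material
2 | diethyl malonate | CCOC(=O)CC(=O)OCC | starting material
3 | diethyl 2-(3,4,5-trimethoxybenzylidene)malonate | CCOC(=O)C(=Cc1cc(OC)c(OC)c(OC)c1)C(=O)OCC | intermediate
4 | propargyl alcohol | C#CCO | starting material
5 | 4-iodo-1,2-dimethoxybenzene | COc1ccc(I)cc1OC | starting material
6 | lithium prop-2-yn-1-olate (formed in the flask) | [Li+].[O-]CC#C | intermediate
7 | lithium enolate of diethyl 2-[(prop-2-yn-1-yloxy)(3,4,5-trimethoxyphenyl)methyl]malonate (racemic, formed in the flask) | [Li+].CCOC([O-])=C(C(=O)OCC)C(OCC#C)c1cc(OC)c(OC)c(OC)c1 | intermediate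
8 | diethyl (Z)-4-(3,4-dimethoxybenzylidene)-2-(3,4,5-trimethoxyphenyl)dihydrofuran-3,3(2H)-dicarboxylate (racemic) | CCOC(=O)C1(C(=O)OCC)C(c2cc(OC)c(OC)c(OC)c2)OC/C1=C\c1ccc(OC)c(OC)c1 | intermediate
9 | ethyl 4-(3,4-dimethoxybenzyl)-2-(3,4,5-trimethoxyphenyl)-2,5-dihydrofuran-3-carboxylate (racemic) | CCOC(=O)C1=C(Cc2ccc(OC)c(OC)c2)COC1c1cc(OC)c(OC)c(OC)c1 | intermediate
10 | 4-(3,4-dimethoxybenzyl)-2-(3,4,5-trimethoxyphenyl)-2,5-dihydrofuran-3-carboxylic acid (racemic) | OC(=O)C1=C(Cc2ccc(OC)c(OC)c2)COC1c1cc(OC)c(OC)c(OC)c1 | intermediate
11 | 1-phenylethylammonium (S)-4-(3,4-dimethoxybenzyl)-2-(3,4,5-trimethoxyphenyl)-2,5-dihydrofuran-3-carboxylate (one diastereomer; amine drawn without its configuration here and in step 5) | CC([NH3+])c1ccccc1.COc1ccc(CC2=C(C(=O)[O-])[C@H](c3cc(OC)c(OC)c(OC)c3)OC2)cc1OC | intermediate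
12 | (S)-4-(3,4-dimethoxybenzyl)-2-(3,4,5-trimethoxyphenyl)-2,5-dihydrofuran-3-carboxylic acid (used as its EtOAc solution) | COc1ccc(CC2=C(C(=O)O)[C@H](c3cc(OC)c(OC)c(OC)c3)OC2)cc1OC | intermediate
13 | (2R,3S,4R)-4-(3,4-dimethoxybenzyl)-2-(3,4,5-trimethoxyphenyl)tetrahydrofuran-3-carboxylic acid | COc1ccc(C[C@H]2CO[C@@H](c3cc(OC)c(OC)c(OC)c3)[C@H]2C(=O)O)cc1OC | intermediate
14 | [(2R,3R,4R)-4-(3,4-dimethoxybenzyl)-2-(3,4,5-trimethoxyphenyl)tetrahydrofuran-3-yl]methanol | COc1ccc(C[C@H]2CO[C@@H](c3cc(OC)c(OC)c(OC)c3)[C@H]2CO)cc1OC | target

**Step count**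

Total steps: 7. Longest linear sequence: 7 steps (1 → 3 → 8 → 9 → 10 → 11 → 13 → 14).

**Steps most likely to fail**

1. Step 6 (hydrogenation). The tetrasubstituted, acid-conjugated alkene may be reduced only slowly on the metal surface. That would let hydrogenolysis of the allylic and benzylic C2–O bond compete, or let the alkene migrate to C2=C3, which would erase the resolved centre. The fallback sets out from acid 12 and changes both the oxidation level and the type of catalyst. The carboxyl group is reduced first (LiAlH4, Et2O, 0 °C) to the allylic alcohol [(S)-4-(3,4-dimethoxybenzyl)-2-(3,4,5-trimethoxyphenyl)-2,5-dihydrofuran-3-yl]methanol F1. F1 is then hydrogenated homogeneously with [Ir(cod)(PCy3)(py)]PF6 (catalytic) under H2 in CH2Cl2 at rt. This cationic iridium complex, held by the hydroxyl group, saturates tetrasubstituted alkenes without cleaving benzylic ethers and should again add on the face away from the C2 aryl group. The product is target 14, where the route is rejoined.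

2. Step 5 (resolution). The two diastereomeric salts may fail to crystallise, or may crystallise together without discrimination. The fallback sets out from racemic acid 10 and separates covalent diastereomers instead. The acid chloride (oxalyl chloride, catalytic DMF, CH2Cl2) acylates the lithium salt of (S)-4-benzyloxazolidin-2-one (n-BuLi, THF, −78 °C), and the two imides are separated by chromatography on silica. The imide with the (S)-configured C2, (S)-4-benzyl-3-[(S)-4-(3,4-dimethoxybenzyl)-2-(3,4,5-trimethoxyphenyl)-2,5-dihydrofuran-3-carbonyl]oxazolidin-2-one F2, is cleaved with LiOH/H2O2 (THF–H2O, 0 °C). This returns free (S)-acid 12, which enters step 6 at the hydrogenation stage.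

3. Step 3 (dealkoxycarbonylation and alkene shift). At 150 °C the dienolate may be protonated so that the alkene stays exocyclic and conjugated to the aryl ring, or the dihydrofuran may be dehydrogenated to the furan with loss of the C2 hydrogen. The fallback sets out from diester 8 and removes the carboxyl group under mild, stepwise conditions. One ester is saponified (KOH, 1.1 equiv, EtOH–H2O, rt) to the half-ester 4-(3,4-dimethoxybenzylidene)-3-(ethoxycarbonyl)-2-(3,4,5-trimethoxyphenyl)tetrahydrofuran-3-carboxylic acid F3. This malonic half-acid should lose CO2 on gentle heating (toluene, 100 °C, Ar). DBU in CH2Cl2 at rt then moves the alkene into conjugation with the ester, giving ester 9, where the route is rejoined.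

**Further compounds**

F1 | step 6 | [(S)-4-(3,4-dimethoxybenzyl)-2-(3,4,5-trimethoxyphenyl)-2,5-dihydrofuran-3-yl]methanol | COc1ccc(CC2=C(CO)[C@H](c3cc(OC)c(OC)c(OC)c3)OC2)cc1OC
F2 | step 5 | (S)-4-benzyl-3-[(S)-4-(3,4-dimethoxybenzyl)-2-(3,4,5-trimethoxyphenyl)-2,5-dihydrofuran-3-carbonyl]oxazolidin-2-one | COc1ccc(CC2=C(C(=O)N3[C@@H](Cc4ccccc4)COC3=O)[C@H](c3cc(OC)c(OC)c(OC)c3)OC2)cc1OC
F3 | step 3 | 4-(3,4-dimethoxybenzylidene)-3-(ethoxycarbonyl)-2-(3,4,5-trimethoxyphenyl)tetrahydrofuran-3-carboxylic acid (racemic, both C3 diastereomers) | CCOC(=O)C1(C(=O)O)C(c2cc(OC)c(OC)c(OC)c2)OC/C1=C\c1ccc(OC)c(OC)c1
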